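**Retrosynthetic overview**
1. The last disconnection is the bond between the styrenyl CH and ring carbon C1 of the 3,4-dimethoxyphenyl group. It opens to two C–H partners: veratrole (C4–H) and the terminal =CH2 of an allyl ester. Both carbons are nucleophilic, so they are joined by an oxidative (dehydrogenative Heck, Fujiwara–Moritani) coupling, which also sets the E alkene and the 1,2,4-pattern and finishes the molecule.
2. Enabling feature: in the veratrole ring, C4–H and C5–H are symmetry-equivalent, each para to a methoxy oxygen and unflanked, while C3 and C6 sit next to OMe. In the partner, the O–C(=O) group on the allylic CH2 chelates palladium, and the allyl CH=CH2 is the only monosubstituted alkene.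
3. Allyl diester: the CH2–O bond is made by a Mitsunobu reaction of allyl sarracinate with angelic acid, so the angelate is never acyl-activated.
4. Allyl sarracinate comes from carboxylate allylation of (Z)-2-(hydroxymethyl)but-2-enoic acid. That acid comes from (Z)-2-iodobut-2-en-1-ol (iodine replaced by CO2H with retention), which is made from crotonaldehyde.
5. No ring is formed in the route; the only ring, the benzene ring, is bought as veratrole.

Key step: step 6

Assumption: commercial angelic acid is taken as the geometrically pure Z acid and is used without further treatment.

**Step 1**
Reactants: 1 (E)-crotonaldehyde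
Product: 2 (Z)-2-iodobut-2-enal
Conditions: I2 (1.5 equiv), K2CO3 (1.2 equiv), DMAP (0.2 equiv), THF–H2O, 0 °C to rt
Reagents that add atoms: iodine, [I][I]
Why: Amine-catalysed α-iodination of an enal (Morita–Baylis–Hillman-type conjugate addition of DMAP, iodination of the enolate, E1cB loss of DMAP) should give the isomer with CH3 trans to CHO and therefore cis to iodine, which is the geometry needed later for the central but-2-enoate.

**Step 2**
Reactants: 2 (Z)-2-iodobut-2-enal
Product: 3 (Z)-2-iodobut-2-en-1-ol
Conditions: NaBH4, THF–H2O 9:1, 0 °C
Reagents that add atoms: none
Why: Borohydride 1,2-reduction of the aldehyde should leave the alkenyl iodide and its geometry untouched.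

**Step 3**
Reactants: 3 (Z)-2-iodobut-2-en-1-ol
Product: 5 (Z)-2-(hydroxymethyl)but-2-enoic acid (sarracinic acid), via dilithiated alkoxide 4 (not isolated)
Conditions: t-BuLi (3.1 equiv), Et2O, −78 °C; then dry CO2, −78 °C to 0 °C; then dilute aq HCl, extraction with EtOAc
Reagents that add atoms: carbon dioxide, O=C=O
Why: Deprotonation followed by iodine–lithium exchange should give an alkenyllithium that is configurationally stable at −78 °C, and its carboxylation proceeds with retention, so CO2H takes the place of iodine cis to CH3 (Z).

**Step 4**
Reactants: 5 (Z)-2-(hydroxymethyl)but-2-enoic acid; 6 allyl bromide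
Product: 7 allyl (Z)-2-(hydroxymethyl)but-2-enoate
Conditions: KHCO3 (1.5 equiv), 6 (1.2 equiv), DMF, rt
Reagents that add atoms: none
Why: SN2 O-alkylation of the carboxylate should be chemoselective, because hydrogencarbonate is too weak a base to deprotonate the alcohol or to isomerise the Z alkene.

**Step 5**
Reactants: 7 allyl (Z)-2-(hydroxymethyl)but-2-enoate; 8 angelic acid, (Z)-2-methylbut-2-enoic acid
Product: 9 allyl (Z)-2-({[(Z)-2-methylbut-2-enoyl]oxy}methyl)but-2-enoate
Conditions: PPh3 (1.2 equiv), DIAD (1.25 equiv), THF, 0 °C (betaine preformed); then 8, then 7, 0 °C to rt
Reagents that add atoms: none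
Why: The Mitsunobu esterification activates the primary allylic alcohol and not the acid, so the angelate never becomes an acyl-activated species that drifts to tiglate, and SN2 attack at the open CH2 should win over SN2' attack at the methyl-bearing alkene carbon.

**Step 6**
Reactants: 9 allyl (Z)-2-({[(Z)-2-methylbut-2-enoyl]oxy}methyl)but-2-enoate; 10 veratrole (1,2-dimethoxybenzene)
Product: 11 Morinin L
Conditions: Pd(OAc)2 (10 mol %), 3-methyl-2-(phenylthio)butanoic acid (10 mol %), PhCO3t-Bu (1.2 equiv), 10 (5 equiv), 1,2-dichloroethane, 60 °C
Reagents that add atoms: none
Why: Carboxylate-assisted concerted palladation of veratrole by the divalent palladium carboxylate gives a 3,4-dimethoxyphenylpalladium species, the terminal CH=CH2 of 9 inserts syn with the aryl group going to the CH2 terminus, syn β-hydride elimination of the benzylic hydrogen releases 11, and PhCO3t-Bu reoxidises zerovalent palladium. The closest known reaction type is the Fujiwara–Moritani (dehydrogenative Heck) olefination of electron-rich arenes, including its variant with allylic esters in which the ester is retained, so two C–H carbons of like nucleophilic polarity are joined without prefunctionalisation. No ring is closed and no stereocentre is formed; the E geometry follows from the syn-insertion/syn-elimination sequence through the conformer that keeps the aryl and CH2O groups apart. Site selectivity on the arene is secured by the ring itself, since C4–H and C5–H are equivalent by symmetry, para to a methoxy group and unhindered, whereas C3–H and C6–H are flanked by OMe, and the thioether–carboxylate ligand reinforces this bias. Chemoselectivity among the three alkenes is secured because only the allyl group is monosubstituted, the two but-2-enoate alkenes being trisubstituted, α-branched and electron-poor and so inert to carbopalladation. Retention of both allylic C–O bonds is secured by coordination of the allyl ester carbonyl oxygen to palladium in a six-membered chelate that holds the C–O bond out of alignment for β-acyloxy elimination, by the absence of phosphine so that zerovalent palladium is reoxidised before it can ionise an allylic ester, and by the non-ionising solvent.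

**Compound list**
1 | (E)-crotonaldehyde | C/C=C/C=O | starting material
2 | (Z)-2-iodobut-2-enal (CH3 cis to iodine) | C/C=C(\I)C=O | intermediate
3 | (Z)-2-iodobut-2-en-1-ol (CH3 cis to iodine) | C/C=C(\I)CO | intermediate
4 | dilithiated alkoxide, lithium 2-lithiobut-2-en-1-olate (CH3 cis to the carbon-bound lithium) | C/C=C(\[Li])CO[Li] | intermediate
5 | (Z)-2-(hydroxymethyl)but-2-enoic acid (sarracinic acid, CH3 cis to CO2H) | C/C=C(/CO)C(=O)O | intermediate
6 | allyl bromide | C=CCBr | starting material
7 | allyl (Z)-2-(hydroxymethyl)but-2-enoate | C/C=C(/CO)C(=O)OCC=C | intermediate
8 | angelic acid, (Z)-2-methylbut-2-enoic acid | C/C=C(/C)C(=O)O | starting material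
9 | allyl (Z)-2-({[(Z)-2-methylbut-2-enoyl]oxy}methyl)but-2-enoate | C/C=C(/C)C(=O)OC/C(=C/C)C(=O)OCC=C | intermediate
10 | veratrole (1,2-dimethoxybenzene) | COc1ccccc1OC | starting material
11 | Morinin L, (E)-3-(3,4-dimethoxyphenyl)allyl (Z)-2-({[(Z)-2-methylbut-2-enoyl]oxy}methyl)but-2-enoate | C/C=C(/C)C(=O)OC/C(=C/C)C(=O)OC/C=C/c1ccc(OC)c(OC)c1 | target

**Step count and risks**
Total step count: 6. Longest linear sequence: 6 steps (1 to 11).

Steps most likely to fail:

1. **Step 6.**
   - What may go wrong: β-acyloxy elimination from the alkylpalladium intermediate with loss of the whole acid fragment; competing palladation next to a methoxy group; ionisation of the electron-rich cinnamyl ester once formed; Z-to-E drift of the two but-2-enoate units through reversible hydropalladation.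
   - Fallback: a redox-neutral Heck–Matsuda arylation with a prefunctionalised arene. It sets out from 9 and comes back at 11.
   - Commercial 3,4-dimethoxyaniline F1 is diazotised (NaNO2, aq HBF4, 0 °C) to 3,4-dimethoxybenzenediazonium tetrafluoroborate F2.
   - F2 is then coupled with 9 (Pd2(dba)3, NaOAc, benzonitrile, rt).
   - The ring position is fixed by the carbon–nitrogen bond, the reaction runs at room temperature without phosphine or oxidant, and the cationic arylpalladium species is known to arylate allylic esters at the terminus with retention of the ester.

2. **Step 5.**
   - What may go wrong: allylic transposition by SN2' attack of the carboxylate; erosion of the Z geometry of the central alkene by reversible addition of free phosphine to the activated 2-(oxymethyl)enoate.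
   - Fallback: acyl transfer without any nucleophilic catalyst. It sets out from 8 and 7 and comes back at 9.
   - Angelic acid 8 is converted with 2,4,6-trichlorobenzoyl chloride and Et3N in toluene at rt into (Z)-2-methylbut-2-enoic 2,4,6-trichlorobenzoic anhydride F3.
   - F3 is heated with 7 in toluene at 80 °C, a Yamaguchi-type mixed-anhydride angeloylation that leaves the C–O bond of 7 untouched.

3. **Step 3.**
   - What may go wrong: incomplete halogen–metal exchange; premature protonation of the alkenyllithium; loss of geometry on warming; poor recovery of the small water-soluble acid.
   - Fallback: an acylpalladium route in place of the organolithium. It sets out from 3 and comes back at 7, bypassing 5 and step 4.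
   - Compound 3 is carbonylated directly in the presence of allyl alcohol (PdCl2(PPh3)2, CO 1 atm, i-Pr2NEt, allyl alcohol–THF, 50 °C).
   - Oxidative addition, CO insertion and alcoholysis all proceed with retention at the alkene, and the free hydroxyl group is too poor a leaving group to ionise.

**Further compounds**
F1 | step 6 | 3,4-dimethoxyaniline | COc1ccc(N)cc1OC
F2 | step 6 | 3,4-dimethoxybenzenediazonium tetrafluoroborate | COc1ccc([N+]#N)cc1OC.F[B-](F)(F)F
F3 | step 5 | (Z)-2-methylbut-2-enoic 2,4,6-trichlorobenzoic anhydride | C/C=C(/C)C(=O)OC(=O)c1c(Cl)cc(Cl)cc1Cl
F0 | step 3 | none | none
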